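Decide first whether this flask is a saturated solution or a solid feeding a small dissolved pool, since the two give different answers to the second question.

all flasks: catalyst 300 mM
- Monday's: solid substrate 1.5 M; protic impurity 0.30 M; run made earlier
- Saturday's: solid substrate 3 M; protic impurity 0.45 M; run made earlier
- flask: solid substrate 3.0 M; protic impurity 0.300 M; time 1.0 h

| run | time / min | target / % | starting material / % |
|---|---|---|---|
| Monday's | 6.00 | 0.4 | 2.7 |
| Monday's | 20.0 | 2.0 | 3.4 |
| Monday's | 30.0 | 5.2 | 4.6 |
| Monday's | 50.0 | 14.5 | 5.1 |
| Monday's | 80.0 | 33.7 | 0 |
| Saturday's | 6.00 | 0 | 1.9 |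
| Saturday's | 10.0 | 0 | 1.5 |
| Saturday's | 20.0 | 0.6 | 1.7 |
| Saturday's | 40.0 | 3.6 | 2.1 |
| Saturday's | 80.0 | 17.5 | 2.5 |

(standard deviation of a reading: 0.3 percentage points)
1. the target standing at 1.0 h, as a percentage of the solid substrate charged
2. concentration of starting material in solution at 1.0 h, in percent of saturation

Turn the question round. A pool of starting material at saturation, with solid present, stands still at its ceiling. Monday's pool instead climbs from 0.0405 M at 6.00 min to 0.0765 M at 50.0 min. I therefore read no ceiling in Monday's run and expect this flask, too, to stand well below saturation, though I read no figure for saturation itself.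

Work instead with the fraction of solid left. Monday's starting material reads 5.1 % at 50.0 min and 0 % at 80.0 min, so I take its solid to have ended between those times. That brackets the feed F, the molar rate at which solid enters solution, a zero-order supply:

F from 0.0187 M min⁻¹ to 0.0300 M min⁻¹

Saturday's pool at 80.0 min, 0.0750 M, is close to Monday's at 50.0 min on twice the solid, though with more protic impurity, so I assume that F does not depend on the charge and carry it over unchanged. With t the time and c the solid charged, the fraction left is:

f = 1 − F t / c, from 40.0 % to 62.5 % in this flask

The forecast gave 11 % and 75 %, with saturation “which I guess at about 0.1 M”. The flask gives 10.8 % and 5.92 %, with 43.8 % solid left, inside my bracket .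

    starting material → intermediate (k = 0.353 min⁻¹)
    catalyst + intermediate → catalyst + target (k = 0.0377 L mol⁻¹ min⁻¹)
    starting material + protic impurity → quenched substrate (k = 1.08 L mol⁻¹ min⁻¹)
    solid substrate ⇌ starting material, rate k4*(cs4 - [starting material]) while solid is left; crystals form when [starting material] > cs4 (solubility = 1.30 M, k = 0.0227 min⁻¹)

The neighbouring flask carries 1.2 M of protic impurity. F holds no impurity term, so the reckoning again gives 40.0 % to 62.5 %, and that flask shows 42.4 % solid left at 1.00 h, inside that bracket . Its quenched substrate stands at 34.4 % against 9.82 % in this flask, and its target at 4.88 %.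

The data were computed on assumed constants.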